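**Strategy**

The route rests on cutting the benzofuran C3–C3a bond. The furan ring of the target (O1, C2, C3, C3a, C7a) is the pyranone ring of a flavanone with its carbonyl carbon excised, and the phloroglucinol-derived benzo ring (ring A, C3a–C7a) is a first-rate migrating group. In one operation an oxidative 1,2-aryl shift moves the ring A carbon from the carbonyl carbon to C3, closing the five-membered ring and leaving the extruded carbon as a removable methyl ester. The precursor is a racemic 5-methoxy-7-benzyloxyflavanone whose 2-aryl group is the finished 7-methoxy-2,2-dimethylchroman-5-yl unit. Aromatisation, decarboxylation and a C7-directed Claisen rearrangement complete the target.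

Key step: step 7

Remark on the chemistry: the target is achiral, so 10–13 are carried as racemates (one enantiomer drawn in the SMILES) and their stereocentres are erased at the aromatisation in step 8; 1, 2, 7 and 18 are taken as catalogue chemicals.

**Route**

Step 1
Reactants: 1 3-hydroxy-5-methoxybenzaldehyde; 2 3-chloro-3-methylbut-1-yne
Product: 3 3-methoxy-5-[(2-methylbut-3-yn-2-yl)oxy]benzaldehyde
Conditions: K2CO3, KI (cat.), CuI (cat.), DMF, 65 °C
Reagents that add atoms: none
Why: Williamson-type O-alkylation of the phenoxide by a tertiary propargylic chloride, made feasible by copper acetylide-assisted ionisation of the chloride, should leave the aldehyde untouched and creates no stereocentre.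

Step 2
Reactants: 3 3-methoxy-5-[(2-methylbut-3-yn-2-yl)oxy]benzaldehyde
Product: 5 7-methoxy-2,2-dimethyl-2H-chromene-5-carbaldehyde, via allenyl phenol 4 (not isolated)
Conditions: PhNEt2, 190 °C
Reagents that add atoms: none
Why: An aromatic propargyl Claisen rearrangement ([3,3] shift) should give allenyl phenol 4, which closes to the 2H-chromene by 1,5-hydrogen shift and oxa-6π-electrocyclisation; the shift is expected at the carbon between the ether oxygen and the formyl group because a meta acceptor directs toward itself and a meta donor (OMe) directs para to itself, and both point to that carbon.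

Step 3
Reactants: 5 7-methoxy-2,2-dimethyl-2H-chromene-5-carbaldehyde
Product: 6 7-methoxy-2,2-dimethylchroman-5-carbaldehyde
Conditions: H2 (1 atm), Pd/C, Ph2S (cat.), EtOAc, rt
Reagents that add atoms: none
Why: Chemoselective catalytic hydrogenation, in which diphenyl sulfide tempers Pd/C so that the cis-disubstituted styrenic C3–C4 alkene is saturated while the aromatic aldehyde is not reduced.

Step 4
Reactants: 7 1-(2,4-dihydroxy-6-methoxyphenyl)ethan-1-one
Product: 8 1-[4-(benzyloxy)-2-hydroxy-6-methoxyphenyl]ethan-1-one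
Conditions: BnBr (1.05 equiv), K2CO3, acetone, reflux
Reagents that add atoms: benzyl bromide, BrCc1ccccc1
Why: Williamson ether synthesis at the only non-chelated phenol, since the 2-OH is held in a six-membered hydrogen bond to the acetyl carbonyl and should stay free.

Step 5
Reactants: 8 1-[4-(benzyloxy)-2-hydroxy-6-methoxyphenyl]ethan-1-one; 6 7-methoxy-2,2-dimethylchroman-5-carbaldehyde
Product: 9 (E)-1-[4-(benzyloxy)-2-hydroxy-6-methoxyphenyl]-3-(7-methoxy-2,2-dimethylchroman-5-yl)prop-2-en-1-one
Conditions: KOH (50% aq.), EtOH, rt; then dilute HCl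
Reagents that add atoms: none
Why: Claisen–Schmidt (crossed aldol) condensation of the methyl ketone enolate with a non-enolisable aldehyde, with E1cB dehydration giving the thermodynamically preferred E-enone.

Step 6
Reactants: 9 (E)-1-[4-(benzyloxy)-2-hydroxy-6-methoxyphenyl]-3-(7-methoxy-2,2-dimethylchroman-5-yl)prop-2-en-1-one
Product: 10 7-(benzyloxy)-5-methoxy-2-(7-methoxy-2,2-dimethylchroman-5-yl)chroman-4-one (racemic)
Conditions: NaOAc, EtOH, reflux
Reagents that add atoms: none
Why: Base-mediated intramolecular oxa-Michael addition (6-endo-trig) of the 2'-phenoxide to the enone, favoured because the 6'-methoxy group twists the aryl ketone out of conjugation; the single stereocentre C2 forms as a racemate and is removed later.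

Step 7
Reactants: 10 7-(benzyloxy)-5-methoxy-2-(7-methoxy-2,2-dimethylchroman-5-yl)chroman-4-one (racemic)
Product: 13 methyl trans-6-(benzyloxy)-4-methoxy-2-(7-methoxy-2,2-dimethylchroman-5-yl)-2,3-dihydrobenzofuran-3-carboxylate (racemic), via enol methyl ether 11 (not isolated), via iodanyl dimethyl ketal 12 (not isolated)
Conditions: PhI(OAc)2 (1.2 equiv), conc. H2SO4 (0.3 equiv), HC(OMe)3, 0 °C to rt
Reagents that add atoms: trimethyl orthoformate, COC(OC)OC
Why: Acid and the orthoformate should turn the ketone into enol ether 11, which attacks the trivalent iodine reagent at C3 on the face opposite the C2 aryl group, and methanol released from the orthoformate caps C4 to give ketal 12 with a C3–I bond. Loss of iodobenzene is then assisted by ring A: the ring A carbon (old C4a) shifts from C4 to C3 through a bridged phenonium-type transition state anti to the leaving iodine, and the resulting dimethoxycarbenium ion collapses to the methyl ester. The closest known reaction type is the oxidative ring contraction of flavanones and other cyclic aryl ketones by PhI(OAc)2 or Tl(NO3)3 in trimethyl orthoformate. The five-membered ring is closed by ring contraction of the pyranone (a semipinacol-like 1,2-aryl migration forming C3–C3a), not by cyclisation of an open chain. The new stereocentre C3 is set by substrate control from C2, since trans delivery of iodine followed by inversion places the ester trans to the aryl group, which is also the thermodynamic arrangement. The step needs ring A migration to beat 2-aryl migration (isoflavone) and elimination (flavone), and ring A carries oxygen donors ortho and para to the migrating carbon whereas the chromanyl group has its oxygens meta to its attachment carbon and bridges poorly.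

Step 8
Reactants: 13 methyl trans-6-(benzyloxy)-4-methoxy-2-(7-methoxy-2,2-dimethylchroman-5-yl)-2,3-dihydrobenzofuran-3-carboxylate (racemic)
Product: 14 methyl 6-(benzyloxy)-4-methoxy-2-(7-methoxy-2,2-dimethylchroman-5-yl)benzofuran-3-carboxylate
Conditions: DDQ (1.2 equiv), 1,4-dioxane, 80 °C
Reagents that add atoms: none
Why: DDQ dehydrogenation, in which hydride abstraction from C3–H (benzylic to the trioxygenated ring A) and loss of the C2 proton should give the aromatic furan ring and remove both stereocentres; should the chroman C3–C4 bond also be dehydrogenated, the hydrogenation of step 11 would restore it.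

Step 9
Reactants: 14 methyl 6-(benzyloxy)-4-methoxy-2-(7-methoxy-2,2-dimethylchroman-5-yl)benzofuran-3-carboxylate
Product: 15 6-(benzyloxy)-4-methoxy-2-(7-methoxy-2,2-dimethylchroman-5-yl)benzofuran-3-carboxylic acid
Conditions: KOH, EtOH/H2O, reflux; then aq. HCl
Reagents that add atoms: potassium hydroxide, [K+].[OH-]
Why: Saponification (acyl–oxygen cleavage) of the hindered methyl ester under forcing alkaline conditions, safe now that aromatisation has removed the β-aryloxy elimination pathway, with the benzyl and methyl ethers inert to hydroxide.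

Step 10
Reactants: 15 6-(benzyloxy)-4-methoxy-2-(7-methoxy-2,2-dimethylchroman-5-yl)benzofuran-3-carboxylic acid
Product: 16 6-(benzyloxy)-4-methoxy-2-(7-methoxy-2,2-dimethylchroman-5-yl)benzofuran
Conditions: Cu2O (cat.), 1,10-phenanthroline (cat.), NMP/quinoline, 170 °C
Reagents that add atoms: none
Why: Copper-catalysed protodecarboxylation of a heteroaryl carboxylic acid through an aryl–copper intermediate that is protonated at C3, helped by the electron-rich benzofuran nucleus and by relief of crowding between the 2-aryl and 4-methoxy groups.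

Step 11
Reactants: 16 6-(benzyloxy)-4-methoxy-2-(7-methoxy-2,2-dimethylchroman-5-yl)benzofuran
Product: 17 4-methoxy-2-(7-methoxy-2,2-dimethylchroman-5-yl)benzofuran-6-ol
Conditions: H2 (1 atm), Pd/C, EtOAc/EtOH, rt
Reagents that add atoms: none
Why: Catalytic hydrogenolysis of the benzyl aryl ether, under which the methyl ethers and the chroman are inert and the aromatic furan ring should not be reduced at balloon pressure and room temperature.

Step 12
Reactants: 17 4-methoxy-2-(7-methoxy-2,2-dimethylchroman-5-yl)benzofuran-6-ol; 18 1-bromo-3-methylbut-2-ene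
Product: 19 4-methoxy-2-(7-methoxy-2,2-dimethylchroman-5-yl)-6-[(3-methylbut-2-en-1-yl)oxy]benzofuran
Conditions: K2CO3, acetone, reflux
Reagents that add atoms: none
Why: Williamson ether synthesis (SN2 at a primary allylic bromide) on the only free phenol, with O-alkylation favoured by the potassium phenoxide in a polar aprotic medium.

Step 13
Reactants: 19 4-methoxy-2-(7-methoxy-2,2-dimethylchroman-5-yl)-6-[(3-methylbut-2-en-1-yl)oxy]benzofuran
Product: 21 4-methoxy-2-(7-methoxy-2,2-dimethylchroman-5-yl)-7-(2-methylbut-3-en-2-yl)benzofuran-6-ol, via ortho dienone 20 (not isolated)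
Conditions: PhNEt2, 200 °C
Reagents that add atoms: none
Why: Aromatic Claisen rearrangement, a [3,3] sigmatropic shift through a chair transition state that attaches the dimethyl-bearing allyl terminus to C7 (dienone 20, which tautomerises) and so gives the 1,1-dimethylallyl group; C7 should be preferred over C5 because the benzofuran C6–C7 bond has the higher double-bond character (as 2-naphthyl allyl ethers go to C1) and C5 is screened by the 4-methoxy group.

Step 14
Reactants: 21 4-methoxy-2-(7-methoxy-2,2-dimethylchroman-5-yl)-7-(2-methylbut-3-en-2-yl)benzofuran-6-ol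
Product: 22 2-(7-hydroxy-2,2-dimethylchroman-5-yl)-7-(2-methylbut-3-en-2-yl)benzofuran-4,6-diol
Conditions: NaSEt (excess), DMF, 140 °C; then dilute HCl
Reagents that add atoms: none
Why: Nucleophilic (SN2) O-demethylation by ethanethiolate at both methyl carbons, a soft nucleophile that should leave the terminal alkene, the tertiary chroman ether and the benzofuran untouched; excess reagent and high temperature are used because the C6 phenoxide slows cleavage of the C4 methyl ether.

**Compound list**

1 | 3-hydroxy-5-methoxybenzaldehyde | O=Cc1cc(O)cc(OC)c1 | starting material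
2 | 3-chloro-3-methylbut-1-yne | C#CC(C)(C)Cl | starting material
3 | 3-methoxy-5-[(2-methylbut-3-yn-2-yl)oxy]benzaldehyde | O=Cc1cc(OC)cc(OC(C)(C)C#C)c1 | intermediate
4 | 3-hydroxy-5-methoxy-2-(3-methylbuta-1,2-dien-1-yl)benzaldehyde (allenyl phenol, not isolated) | O=Cc1cc(OC)cc(O)c1C=C=C(C)C | intermediate
5 | 7-methoxy-2,2-dimethyl-2H-chromene-5-carbaldehyde | O=Cc1cc(OC)cc2OC(C)(C)C=Cc12 | intermediate
6 | 7-methoxy-2,2-dimethylchroman-5-carbaldehyde | O=Cc1cc(OC)cc2OC(C)(C)CCc12 | intermediate
7 | 1-(2,4-dihydroxy-6-methoxyphenyl)ethan-1-one | CC(=O)c1c(O)cc(O)cc1OC | starting material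
8 | 1-[4-(benzyloxy)-2-hydroxy-6-methoxyphenyl]ethan-1-one | CC(=O)c1c(O)cc(OCc2ccccc2)cc1OC | intermediate
9 | (E)-1-[4-(benzyloxy)-2-hydroxy-6-methoxyphenyl]-3-(7-methoxy-2,2-dimethylchroman-5-yl)prop-2-en-1-one | O=C(/C=C/c1cc(OC)cc2OC(C)(C)CCc12)c1c(O)cc(OCc2ccccc2)cc1OC | intermediate
10 | 7-(benzyloxy)-5-methoxy-2-(7-methoxy-2,2-dimethylchroman-5-yl)chroman-4-one (racemic, one enantiomer drawn) | O=C1C[C@H](c2cc(OC)cc3OC(C)(C)CCc23)Oc2cc(OCc3ccccc3)cc(OC)c12 | intermediate
11 | 7-(benzyloxy)-4,5-dimethoxy-2-(7-methoxy-2,2-dimethylchroman-5-yl)-2H-chromene (enol methyl ether, racemic, not isolated) | COC1=C[C@H](c2cc(OC)cc3OC(C)(C)CCc23)Oc2cc(OCc3ccccc3)cc(OC)c12 | intermediate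
12 | [2,3-trans-7-(benzyloxy)-4,4,5-trimethoxy-2-(7-methoxy-2,2-dimethylchroman-5-yl)chroman-3-yl](phenyl)-λ3-iodanyl acetate (racemic, not isolated) | COC1(OC)[C@@H](I(OC(C)=O)c2ccccc2)[C@H](c2cc(OC)cc3OC(C)(C)CCc23)Oc2cc(OCc3ccccc3)cc(OC)c12 | intermediate
13 | methyl trans-6-(benzyloxy)-4-methoxy-2-(7-methoxy-2,2-dimethylchroman-5-yl)-2,3-dihydrobenzofuran-3-carboxylate (racemic, one enantiomer drawn) | COC(=O)[C@H]1[C@H](c2cc(OC)cc3OC(C)(C)CCc23)Oc2cc(OCc3ccccc3)cc(OC)c12 | intermediate
14 | methyl 6-(benzyloxy)-4-methoxy-2-(7-methoxy-2,2-dimethylchroman-5-yl)benzofuran-3-carboxylate | COC(=O)c1c(-c2cc(OC)cc3OC(C)(C)CCc23)oc2cc(OCc3ccccc3)cc(OC)c12 | intermediate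
15 | 6-(benzyloxy)-4-methoxy-2-(7-methoxy-2,2-dimethylchroman-5-yl)benzofuran-3-carboxylic acid | OC(=O)c1c(-c2cc(OC)cc3OC(C)(C)CCc23)oc2cc(OCc3ccccc3)cc(OC)c12 | intermediate
16 | 6-(benzyloxy)-4-methoxy-2-(7-methoxy-2,2-dimethylchroman-5-yl)benzofuran | COc1cc(OCc2ccccc2)cc2oc(-c3cc(OC)cc4OC(C)(C)CCc34)cc12 | intermediate
17 | 4-methoxy-2-(7-methoxy-2,2-dimethylchroman-5-yl)benzofuran-6-ol | COc1cc(O)cc2oc(-c3cc(OC)cc4OC(C)(C)CCc34)cc12 | intermediate
18 | 1-bromo-3-methylbut-2-ene | CC(C)=CCBr | starting material
19 | 4-methoxy-2-(7-methoxy-2,2-dimethylchroman-5-yl)-6-[(3-methylbut-2-en-1-yl)oxy]benzofuran | COc1cc(OCC=C(C)C)cc2oc(-c3cc(OC)cc4OC(C)(C)CCc34)cc12 | intermediate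
20 | 4-methoxy-2-(7-methoxy-2,2-dimethylchroman-5-yl)-7-(2-methylbut-3-en-2-yl)benzofuran-6(7H)-one (ortho dienone, racemic, not isolated) | C=CC(C)(C)[C@H]1C(=O)C=C(OC)c2cc(-c3cc(OC)cc4OC(C)(C)CCc34)oc21 | intermediate
21 | 4-methoxy-2-(7-methoxy-2,2-dimethylchroman-5-yl)-7-(2-methylbut-3-en-2-yl)benzofuran-6-ol | C=CC(C)(C)c1c(O)cc(OC)c2cc(-c3cc(OC)cc4OC(C)(C)CCc34)oc12 | intermediate
22 | 2-(7-hydroxy-2,2-dimethylchroman-5-yl)-7-(2-methylbut-3-en-2-yl)benzofuran-4,6-diol (no stereocentre) | C=CC(C)(C)c1c(O)cc(O)c2cc(-c3cc(O)cc4c3CCC(C)(C)O4)oc12 | target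

**Step count and risks**

Total step count: 14. Longest linear sequence: 13 steps (steps 1–3, then 5–14).

Steps most likely to fail:

1. Step 7 (key step). The oxidation may divert into dehydrogenation to the flavone, migration of the 2-aryl group, simple α-methoxylation, or electrophilic attack of the iodine reagent on the resorcinol-type chroman ring. Fallback, setting out from 10 and coming back at 13: deprotonation with LiN(SiMe3)2 in THF at −78 °C and acylation with CF3CO2CH2CF3 would give 2,3-trans-7-(benzyloxy)-5-methoxy-2-(7-methoxy-2,2-dimethylchroman-5-yl)-3-(trifluoroacetyl)chroman-4-one F1. MsN3 and Et3N in MeCN would then effect detrifluoroacetylative diazo transfer to 7-(benzyloxy)-3-diazo-5-methoxy-2-(7-methoxy-2,2-dimethylchroman-5-yl)chroman-4-one F2. Irradiation at 365 nm in MeOH would expel nitrogen and trigger a Wolff rearrangement, in which the same ring A carbon migrates to C3, giving the ketene [6-(benzyloxy)-4-methoxy-2-(7-methoxy-2,2-dimethylchroman-5-yl)benzofuran-3(2H)-ylidene]methanone F3. Methanol would trap the ketene as ester 13, possibly accompanied by methyl cis-6-(benzyloxy)-4-methoxy-2-(7-methoxy-2,2-dimethylchroman-5-yl)-2,3-dihydrobenzofuran-3-carboxylate F4; the two epimers need not be separated because step 8 converts both into 14.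

2. Step 13. The rearrangement may go partly to C5, and the freshly formed ortho-allyl phenol may react on at 200 °C (abnormal Claisen through the phenolic O–H, ring closure of the phenol onto the alkene, or loss of the prenyl group). Fallback, setting out from 19 and coming back at 22: heating 19 in PhNEt2 with Ac2O and NaOAc would acetylate the phenol as soon as the dienone tautomerises, giving 4-methoxy-2-(7-methoxy-2,2-dimethylchroman-5-yl)-7-(2-methylbut-3-en-2-yl)benzofuran-6-yl acetate F5, which lacks the O–H needed for those follow-up reactions. F5 would be taken directly into the NaSEt conditions of step 14, where the thiolate removes the acetyl group and then both methyl groups.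

3. Step 14. The demethylation may stall after the chroman methyl ether has gone, because the C6 phenoxide deactivates the meta C4 methoxy group, and prolonged heating invites thiol addition to the vinyl group. Fallback, setting out from 21 and coming back at 22: 3,4-dihydro-2H-pyran with pyridinium p-toluenesulfonate in CH2Cl2 would mask the phenol as 4-methoxy-2-(7-methoxy-2,2-dimethylchroman-5-yl)-7-(2-methylbut-3-en-2-yl)-6-(tetrahydropyran-2-yloxy)benzofuran F6, so that ring A carries no phenoxide at the outset. NaSEt in DMF at 130 °C would then cleave both methyl ethers to 2-(7-hydroxy-2,2-dimethylchroman-5-yl)-7-(2-methylbut-3-en-2-yl)-6-(tetrahydropyran-2-yloxy)benzofuran-4-ol F7. Pyridinium p-toluenesulfonate in MeOH at 40 °C would remove the acetal to give 22.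

**Further compounds**

F1 | step 7 | 2,3-trans-7-(benzyloxy)-5-methoxy-2-(7-methoxy-2,2-dimethylchroman-5-yl)-3-(trifluoroacetyl)chroman-4-one (racemic) | O=C1[C@@H](C(=O)C(F)(F)F)[C@H](c2cc(OC)cc3OC(C)(C)CCc23)Oc2cc(OCc3ccccc3)cc(OC)c12
F2 | step 7 | 7-(benzyloxy)-3-diazo-5-methoxy-2-(7-methoxy-2,2-dimethylchroman-5-yl)chroman-4-one (racemic) | O=C1C(=[N+]=[N-])[C@H](c2cc(OC)cc3OC(C)(C)CCc23)Oc2cc(OCc3ccccc3)cc(OC)c12
F3 | step 7 | [6-(benzyloxy)-4-methoxy-2-(7-methoxy-2,2-dimethylchroman-5-yl)benzofuran-3(2H)-ylidene]methanone (ketene, racemic) | O=C=C1[C@H](c2cc(OC)cc3OC(C)(C)CCc23)Oc2cc(OCc3ccccc3)cc(OC)c12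
F4 | step 7 | methyl cis-6-(benzyloxy)-4-methoxy-2-(7-methoxy-2,2-dimethylchroman-5-yl)-2,3-dihydrobenzofuran-3-carboxylate (racemic) | COC(=O)[C@@H]1[C@H](c2cc(OC)cc3OC(C)(C)CCc23)Oc2cc(OCc3ccccc3)cc(OC)c12
F5 | step 13 | 4-methoxy-2-(7-methoxy-2,2-dimethylchroman-5-yl)-7-(2-methylbut-3-en-2-yl)benzofuran-6-yl acetate | C=CC(C)(C)c1c(OC(C)=O)cc(OC)c2cc(-c3cc(OC)cc4OC(C)(C)CCc34)oc12
F6 | step 14 | 4-methoxy-2-(7-methoxy-2,2-dimethylchroman-5-yl)-7-(2-methylbut-3-en-2-yl)-6-(tetrahydropyran-2-yloxy)benzofuran (racemic) | C=CC(C)(C)c1c(O[C@H]2CCCCO2)cc(OC)c2cc(-c3cc(OC)cc4OC(C)(C)CCc34)oc12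
F7 | step 14 | 2-(7-hydroxy-2,2-dimethylchroman-5-yl)-7-(2-methylbut-3-en-2-yl)-6-(tetrahydropyran-2-yloxy)benzofuran-4-ol (racemic) | C=CC(C)(C)c1c(O[C@H]2CCCCO2)cc(O)c2cc(-c3cc(O)cc4OC(C)(C)CCc34)oc12
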